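## Retrosynthetic overview
1. The thiazolyl‑CH2–CH= bond is made last, by Stille coupling of a 4‑(chloromethyl)thiazole with a (Z)‑pentadienylstannane, so the skipped diene never meets a metathesis catalyst.
2. The (E)‑alkene comes from cross‑metathesis of a thiazole homoallylic alcohol with a vinyl carbinol that already carries the carbamate arm.
3. Key disconnection: the CH2–N bond of the carbamate arm. An enantiotopic‑group‑selective anti‑Markovnikov hydroamination of a prochiral divinyl diol forms this bond and so fixes the tertiary (R)‑carbinol.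
4. The secondary (R)‑carbinol comes from asymmetric allylboration of an α‑quaternary thiazolyl aldehyde.
5. The only ring, the thiazole, is formed at the start of its branch by Hantzsch condensation.

The sense of induction in step 2 cannot be read from precedent, so the DTBM‑SEGPHOS enantiomer that delivers 9 is chosen by a test run; both are equally available.

## Route

Step 1
Reactants: 1 methyl glycolate; 2 vinylmagnesium bromide
Product: 3 2‑ethenylbut‑3‑ene‑1,2‑diol (prochiral divinyl diol)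
Conditions: 2 (3.3 equiv), THF, −78 → 0 °C; sat. aq NH4Cl
Reagents that add atoms: none
Why: Double Grignard 1,2‑addition to an ester, in which the first equivalent only deprotonates the OH and the chelated magnesium alkoxide steers the transient vinyl ketone towards 1,2‑attack; no stereocentre is formed.

Step 2
Reactants: 3 2‑ethenylbut‑3‑ene‑1,2‑diol; 4 1,2‑benzisoxazole; 5 methyl chloroformate
Product: 9 methyl N‑[(3R)‑3‑hydroxy‑3‑(hydroxymethyl)pent‑4‑en‑1‑yl]carbamate, via bis‑silyl ether 6 (not isolated), via silylated salicylaldimine 7 (not isolated), via amino diol 8 (not isolated)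
Conditions: Cu(OAc)2 (4 mol %), DTBM‑SEGPHOS (4.4 mol %, of the hand that gives (R)‑9), PPh3 (8 mol %), (MeO)2MeSiH (5 equiv), THF, rt; 4 (1.05 equiv, syringe pump), 40 °C; NH2OH·HCl, MeOH–H2O, rt; NaHCO3, 5, 0 °C
Reagents that add atoms: none
Why: Proposed new method: enantiotopic‑group‑selective CuH hydroamination of a divinyl carbinol. After in‑situ O‑silylation, the ligated copper hydride adds irreversibly and anti‑Markovnikov to one of the two enantiotopic vinyl groups of 6; Cu goes to the CH2 terminus, so no β‑oxygen can be eliminated, and the C2‑symmetric ligand pocket accepts the fully substituted allylic carbon (large OSi, medium CH2OSi, small vinyl) in only one low‑energy orientation. The primary alkylcopper then attacks N of 4 with N–O cleavage, which forms the C–N bond and fixes the (R)‑carbinol. Any ent‑product still holds the fast‑reacting vinyl group and is drained to the achiral bis‑amine, so ee rises with conversion. The closest known reaction types are CuH‑catalysed anti‑Markovnikov hydroamination of terminal alkenes and of unprotected allylic alcohols (to γ‑amino alcohols) with 1,2‑benzisoxazole as NH2 source, and group‑selective epoxidation of divinyl carbinols; transimination and Schotten–Baumann N‑acylation finish the pot.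

Step 3
Reactants: 10 ethyl 2‑cyano‑2‑methylpropanoate
Product: 11 ethyl 3‑amino‑2,2‑dimethyl‑3‑sulfanylidenepropanoate
Conditions: (NH4)2S (aq, 1.5 equiv), MeOH, 40 °C
Reagents that add atoms: ammonium sulfide, [NH4+].[NH4+].[S-2]
Why: Thiolysis of a nitrile (hydrosulfide addition), in which the α‑ester activates the nitrile and the neopentyl ester resists ammonolysis.

Step 4
Reactants: 11 ethyl 3‑amino‑2,2‑dimethyl‑3‑sulfanylidenepropanoate; 12 1,3‑dichloroacetone
Product: 13 ethyl 2‑[4‑(chloromethyl)‑1,3‑thiazol‑2‑yl]‑2‑methylpropanoate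
Conditions: acetone, MgSO4, reflux; aq NaHCO3
Reagents that add atoms: none
Why: Hantzsch thiazole synthesis, in which S‑alkylation at one CH2Cl and cyclodehydration onto the ketone leave the second CH2Cl at C4.

Step 5
Reactants: 13 ethyl 2‑[4‑(chloromethyl)‑1,3‑thiazol‑2‑yl]‑2‑methylpropanoate
Product: 14 2‑[4‑(chloromethyl)‑1,3‑thiazol‑2‑yl]‑2‑methylpropanal
Conditions: iBu2AlH (1.1 equiv), CH2Cl2, −78 °C; MeOH, aq potassium sodium tartrate
Reagents that add atoms: none
Why: Partial ester reduction, in which the hindered N‑chelated aluminium hemiacetal survives until work‑up; the aldehyde cannot enolise and the CH2Cl group is inert at −78 °C.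

Step 6
Reactants: 14 2‑[4‑(chloromethyl)‑1,3‑thiazol‑2‑yl]‑2‑methylpropanal
Product: 15 (3R)‑2‑[4‑(chloromethyl)‑1,3‑thiazol‑2‑yl]‑2‑methylhex‑5‑en‑3‑ol
Conditions: (+)‑Ipc2B(allyl) (both Ipc groups from (−)‑α‑pinene, Mg‑salt‑free, 1.3 equiv), Et2O–pentane, −100 → −78 °C; H2O2, pH 7 buffer (NaH2PO4/Na2HPO4), MeOH, 0 °C
Reagents that add atoms: (+)‑B‑allyldiisopinocampheylborane, C=CCB([C@H]1C[C@H]2C[C@@H]([C@@H]1C)C2(C)C)[C@H]1C[C@H]2C[C@@H]([C@@H]1C)C2(C)C
Why: Brown asymmetric allylboration through a closed chair transition state, in which the (−)‑α‑pinene reagent attacks the Re face to give the (R)‑alcohol; the buffered non‑amine work‑up spares the CH2Cl group.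

Step 7
Reactants: 15 (3R)‑2‑[4‑(chloromethyl)‑1,3‑thiazol‑2‑yl]‑2‑methylhex‑5‑en‑3‑ol; 9 methyl N‑[(3R)‑3‑hydroxy‑3‑(hydroxymethyl)pent‑4‑en‑1‑yl]carbamate
Product: 16 methyl N‑[(3R,4E,7R)‑8‑[4‑(chloromethyl)‑1,3‑thiazol‑2‑yl]‑3,7‑dihydroxy‑3‑(hydroxymethyl)‑8‑methylnon‑4‑en‑1‑yl]carbamate
Conditions: 9 (1.5 equiv), second‑generation Hoveyda–Grubbs catalyst RuCl2(SIMes)(=CH‑C6H4‑2‑OiPr) (5 mol %, two portions), 1,4‑benzoquinone (10 mol %), CH2Cl2, 40 °C, Ar sparge
Reagents that add atoms: none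
Why: Olefin cross‑metathesis of a fast‑dimerising terminal alkene with a non‑dimerising free tertiary allylic alcohol, which is selective for the cross product; the bulky carbinol enforces the E‑alkene, no stereocentre is touched, and excess 9 is recovered.

Step 8
Reactants: 17 pent‑1‑en‑4‑yne; 18 tributyltin hydride
Product: 19 tributyl[(1Z)‑penta‑1,4‑dien‑1‑yl]stannane
Conditions: ZrCl4 (20 mol %), toluene, 0 °C; Et3N quench
Reagents that add atoms: none
Why: Lewis‑acid‑catalysed anti‑hydrostannation of a terminal alkyne, which gives the (Z)‑1‑stannylalkene and leaves the isolated alkene untouched.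

Step 9
Reactants: 16 methyl N‑[(3R,4E,7R)‑8‑[4‑(chloromethyl)‑1,3‑thiazol‑2‑yl]‑3,7‑dihydroxy‑3‑(hydroxymethyl)‑8‑methylnon‑4‑en‑1‑yl]carbamate; 19 tributyl[(1Z)‑penta‑1,4‑dien‑1‑yl]stannane
Product: 20 methyl N‑[(3R,4E,7R)‑8‑{4‑[(2Z)‑hexa‑2,5‑dien‑1‑yl]‑1,3‑thiazol‑2‑yl}‑3,7‑dihydroxy‑3‑(hydroxymethyl)‑8‑methylnon‑4‑en‑1‑yl]carbamate (target)
Conditions: 19 (1.3 equiv), Pd2(dba)3 (5 mol %), AsPh3 (20 mol %), degassed THF–NMP, 45 °C
Reagents that add atoms: none
Why: Stille coupling, in which zerovalent palladium inserts into the activated heterobenzylic C–Cl bond and the alkenyl group transfers with retention of Z geometry; the neutral conditions tolerate the free triol and the carbamate.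

## Compound list
1 | methyl glycolate | COC(=O)CO | starting material
2 | vinylmagnesium bromide | C=C[Mg]Br | starting material
3 | 2‑ethenylbut‑3‑ene‑1,2‑diol | C=CC(O)(CO)C=C | intermediate
4 | 1,2‑benzisoxazole | c1ccc2c(c1)cno2 | starting material
5 | methyl chloroformate | COC(=O)Cl | starting material
6 | bis[dimethoxy(methyl)silyl] ether of 3 | C=CC(C=C)(CO[Si](C)(OC)OC)O[Si](C)(OC)OC | intermediate
7 | (R)‑N‑alkyl (E)‑salicylaldimine with all three oxygens as SiMe(OMe)2 ethers | C=C[C@@](O[Si](C)(OC)OC)(CO[Si](C)(OC)OC)CC/N=C/c1ccccc1O[Si](C)(OC)OC | intermediate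
8 | (2R)‑2‑(2‑aminoethyl)but‑3‑ene‑1,2‑diol | C=C[C@@](O)(CO)CCN | intermediate
9 | methyl N‑[(3R)‑3‑hydroxy‑3‑(hydroxymethyl)pent‑4‑en‑1‑yl]carbamate | C=C[C@@](O)(CO)CCNC(=O)OC | intermediate
10 | ethyl 2‑cyano‑2‑methylpropanoate | CCOC(=O)C(C)(C)C#N | starting material
11 | ethyl 3‑amino‑2,2‑dimethyl‑3‑sulfanylidenepropanoate | CCOC(=O)C(C)(C)C(N)=S | intermediate
12 | 1,3‑dichloroacetone | ClCC(=O)CCl | starting material
13 | ethyl 2‑[4‑(chloromethyl)‑1,3‑thiazol‑2‑yl]‑2‑methylpropanoate | CCOC(=O)C(C)(C)c1nc(CCl)cs1 | intermediate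
14 | 2‑[4‑(chloromethyl)‑1,3‑thiazol‑2‑yl]‑2‑methylpropanal | O=CC(C)(C)c1nc(CCl)cs1 | intermediate
15 | (3R)‑2‑[4‑(chloromethyl)‑1,3‑thiazol‑2‑yl]‑2‑methylhex‑5‑en‑3‑ol | ClCc1csc(C(C)(C)[C@H](O)CC=C)n1 | intermediate
16 | methyl N‑[(3R,4E,7R)‑8‑[4‑(chloromethyl)‑1,3‑thiazol‑2‑yl]‑3,7‑dihydroxy‑3‑(hydroxymethyl)‑8‑methylnon‑4‑en‑1‑yl]carbamate | ClCc1csc(C(C)(C)[C@H](O)C/C=C/[C@@](O)(CO)CCNC(=O)OC)n1 | intermediate
17 | pent‑1‑en‑4‑yne | C=CCC#C | starting material
18 | tributyltin hydride | CCCC[SnH](CCCC)CCCC | starting material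
19 | tributyl[(1Z)‑penta‑1,4‑dien‑1‑yl]stannane | C=CC/C=C\[Sn](CCCC)(CCCC)CCCC | intermediate
20 | methyl N‑[(3R,4E,7R)‑8‑{4‑[(2Z)‑hexa‑2,5‑dien‑1‑yl]‑1,3‑thiazol‑2‑yl}‑3,7‑dihydroxy‑3‑(hydroxymethyl)‑8‑methylnon‑4‑en‑1‑yl]carbamate | C=CC/C=C\Cc1csc(C(C)(C)[C@H](O)C/C=C/[C@@](O)(CO)CCNC(=O)OC)n1 | target

## Count and risks
Total step count: 9, with no protecting‑group steps.
Longest linear sequence: 6 (steps 3, 4, 5, 6, 7, 9; 10 → 11 → 13 → 14 → 15 → 16 → 20).

**Step 2 (new desymmetrising hydroamination).**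
- Risk: insufficient discrimination between the two vinyl groups, or over‑amination.
- The fallback uses known chemistry only. It sets out from 5 and comes back at 9.
- 5 acylates purchased but‑3‑yn‑1‑amine (NaHCO3, CH2Cl2–H2O) to methyl but‑3‑yn‑1‑ylcarbamate F1.
- Enyne metathesis with ethene (1 atm) and the second‑generation Grubbs catalyst RuCl2(PCy3)(SIMes)(=CHPh) gives methyl (3‑methylidenepent‑4‑en‑1‑yl)carbamate F2.
- mCPBA/NaHCO3 at 0 °C epoxidises the more substituted double bond to racemic methyl [2‑(2‑ethenyloxiran‑2‑yl)ethyl]carbamate F3.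
- Dynamic kinetic asymmetric hydrolysis then delivers 9. The conditions are Pd2(dba)3·CHCl3, the DACH‑naphthyl Trost ligand enantiomer that gives the (R)‑diol, catalytic Et3B and NaHCO3 in CH2Cl2–H2O.
- In this last reaction the tertiary C–O bond forms on a rapidly equilibrating π‑allylpalladium, as established for isoprene monoepoxide.

**Step 7 (cross‑metathesis).**
- Risk: the thiazole or chloromethyl partner deactivates ruthenium, so 15 only dimerises.
- The fallback runs the metathesis before the ring exists. It sets out from 10 and comes back at 16, in the same number of operations.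
- LiBH4 in THF reduces the ester of 10 to 3‑hydroxy‑2,2‑dimethylpropanenitrile F4.
- Iridium‑catalysed transfer‑hydrogenative allylation from the alcohol oxidation level gives (3R)‑3‑hydroxy‑2,2‑dimethylhex‑5‑enenitrile F5. It uses allyl acetate, [Ir(cod)Cl]2, the BINAP enantiomer that gives the (R)‑alcohol, 4‑chloro‑3‑nitrobenzoic acid and Cs2CO3 in THF at 100 °C.
- Cross‑metathesis of F5 with 9 under the step 7 conditions gives methyl N‑[(3R,4E,7R)‑8‑cyano‑3,7‑dihydroxy‑3‑(hydroxymethyl)‑8‑methylnon‑4‑en‑1‑yl]carbamate F6.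
- (NH4)2S converts F6 into methyl N‑[(3R,4E,7R)‑9‑amino‑3,7‑dihydroxy‑3‑(hydroxymethyl)‑8,8‑dimethyl‑9‑sulfanylidenenon‑4‑en‑1‑yl]carbamate F7.
- Hantzsch condensation of F7 with 12 gives 16.

**Step 9 (Stille coupling).**
- Risk: a sluggish chloride, Z→E erosion, or double‑bond migration into conjugation with the thiazole.
- The fallback sets out from 16 and comes back at 20.
- Copper‑mediated sp–sp3 coupling of 16 with 17 (CuI, NaI, K2CO3, DMF, rt) gives methyl N‑[(3R,4E,7R)‑8‑[4‑(hex‑5‑en‑2‑yn‑1‑yl)‑1,3‑thiazol‑2‑yl]‑3,7‑dihydroxy‑3‑(hydroxymethyl)‑8‑methylnon‑4‑en‑1‑yl]carbamate F8.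
- Z‑selective semihydrogenation of the alkyne gives 20. It uses H2 (1 atm), Pd/CaCO3 poisoned with Pb(OAc)2, and quinoline in EtOAc, and is stopped at one equivalent of H2.

## Further compounds
F1 | step 2 | methyl but‑3‑yn‑1‑ylcarbamate | C#CCCNC(=O)OC
F2 | step 2 | methyl (3‑methylidenepent‑4‑en‑1‑yl)carbamate | C=CC(=C)CCNC(=O)OC
F3 | step 2 | racemic methyl [2‑(2‑ethenyloxiran‑2‑yl)ethyl]carbamate | C=CC1(CCNC(=O)OC)CO1
F4 | step 7 | 3‑hydroxy‑2,2‑dimethylpropanenitrile | N#CC(C)(C)CO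
F5 | step 7 | (3R)‑3‑hydroxy‑2,2‑dimethylhex‑5‑enenitrile | N#CC(C)(C)[C@H](O)CC=C
F6 | step 7 | methyl N‑[(3R,4E,7R)‑8‑cyano‑3,7‑dihydroxy‑3‑(hydroxymethyl)‑8‑methylnon‑4‑en‑1‑yl]carbamate | N#CC(C)(C)[C@H](O)C/C=C/[C@@](O)(CO)CCNC(=O)OC
F7 | step 7 | methyl N‑[(3R,4E,7R)‑9‑amino‑3,7‑dihydroxy‑3‑(hydroxymethyl)‑8,8‑dimethyl‑9‑sulfanylidenenon‑4‑en‑1‑yl]carbamate | NC(=S)C(C)(C)[C@H](O)C/C=C/[C@@](O)(CO)CCNC(=O)OC
F8 | step 9 | methyl N‑[(3R,4E,7R)‑8‑[4‑(hex‑5‑en‑2‑yn‑1‑yl)‑1,3‑thiazol‑2‑yl]‑3,7‑dihydroxy‑3‑(hydroxymethyl)‑8‑methylnon‑4‑en‑1‑yl]carbamate | C=CCC#CCc1csc(C(C)(C)[C@H](O)C/C=C/[C@@](O)(CO)CCNC(=O)OC)n1
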